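**Plan**
1. Retrosynthesis (drimane numbering): cut the C11–O aryl ether (Mitsunobu); trace the C6=C7–C8=C12 diene back to a 3-methylcyclohex-2-enone in ring B (C6=O, C7=C8, C12 as methyl); cut ring B at C7–C8 (aldol) and ring A at C5–C10 (Michael) together; finally cut C2–C3 (Grignard).
2. Enabling feature: in ring B, C5–C6–C7 is a masked acetone unit (C6 carbonyl with both α-carbons) and C8–C9–C10 a masked alkylidene acetoacetate (C10 β-carbon, C8 ketone, C9 carrying C11 as ester). One base treatment of an acyclic keto alkylidene-acetoacetate should therefore close ring A and then ring B.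
3. Forward order: C2–C3 chain assembly, Knoevenagel and Wacker steps to arm both ends, double annulation (ring A first, ring B second), removal of the C6 oxygen via the enol triflate, deconjugation to the exocyclic diene, reduction at C11, coumarin ether, desilylation.
4. Stereochemistry: C3 from a CBS reduction; C10 and C5 relayed from C3 in the reversible chair-like Michael closure (C5 enolisable, trans fusion); C9 from kinetic α-protonation of a trienolate anti to the C10 methyl.

Key step: step 8

Remark: positions are given in drimane numbering (ring A = C1–C5, C10; ring B = C5–C10; C11 = CH2O; C12 = exocyclic CH2), and the target is read as 3S,5R,9S,10S (3β-OH, 5α-H, 9β-CH2OAr, 10β-CH3, trans-decalin).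

Step 1
Reactants: 1 2,2-dimethylpent-4-enal; 2 2-(2-bromoethyl)-2-methyl-1,3-dioxolane
Product: 4 rac-4,4-dimethyl-1-(2-methyl-1,3-dioxolan-2-yl)hept-6-en-3-ol, via Grignard reagent 3 (not isolated)
Conditions: Mg, THF, 25 °C (from 2); then 1, THF, −20 → 0 °C; aq. NH4Cl
Reagents that add atoms: none
Why: Grignard addition of the masked 3-oxobutyl nucleophile to the non-enolisable aldehyde forms the C2–C3 bond; the new carbinol centre is racemic and is corrected in steps 2 and 3.

Step 2
Reactants: 4 rac-4,4-dimethyl-1-(2-methyl-1,3-dioxolan-2-yl)hept-6-en-3-ol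
Product: 5 4,4-dimethyl-1-(2-methyl-1,3-dioxolan-2-yl)hept-6-en-3-one
Conditions: (n-Pr4N)RuO4 (5 mol%), N-methylmorpholine N-oxide, 4 Å sieves, CH2Cl2, 25 °C
Reagents that add atoms: none
Why: Ley–Griffith oxidation should convert the hindered secondary alcohol to the ketone under neutral conditions that leave the ketal and the terminal alkene untouched.

Step 3
Reactants: 5 4,4-dimethyl-1-(2-methyl-1,3-dioxolan-2-yl)hept-6-en-3-one
Product: 6 (3S)-4,4-dimethyl-1-(2-methyl-1,3-dioxolan-2-yl)hept-6-en-3-ol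
Conditions: (R)-2-methyl-CBS-oxazaborolidine (0.2 equiv), catecholborane, toluene, −78 °C; then MeOH, aq. NaOH
Reagents that add atoms: none
Why: Corey–Bakshi–Shibata reduction in which the tert-alkyl group acts as the large substituent, so the (R)-catalyst should deliver hydride to give the (S)-carbinol (C3), while catecholborane at low temperature spares the terminal alkene.

Step 4
Reactants: 6 (3S)-4,4-dimethyl-1-(2-methyl-1,3-dioxolan-2-yl)hept-6-en-3-ol
Product: 7 tert-butyl{[(3S)-4,4-dimethyl-1-(2-methyl-1,3-dioxolan-2-yl)hept-6-en-3-yl]oxy}dimethylsilane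
Conditions: t-BuMe2SiOTf, 2,6-lutidine, CH2Cl2, −78 → 0 °C
Reagents that add atoms: tert-butyldimethylsilyl trifluoromethanesulfonate, CC(C)(C)[Si](C)(C)OS(=O)(=O)C(F)(F)F
Why: Silylation of the hindered secondary alcohol with the silyl triflate protects the C3 oxygen against lactol formation and oxa-Michael addition in later steps.

Step 5
Reactants: 7 tert-butyl{[(3S)-4,4-dimethyl-1-(2-methyl-1,3-dioxolan-2-yl)hept-6-en-3-yl]oxy}dimethylsilane
Product: 8 (5S)-5-[(tert-butyldimethylsilyl)oxy]-6,6-dimethylnon-8-en-2-one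
Conditions: pyridinium p-toluenesulfonate (cat.), acetone/H2O (9:1), 50 °C
Reagents that add atoms: water, O
Why: Acid-catalysed acetal hydrolysis should free the C10 methyl ketone while the hindered secondary silyl ether survives the mildly acidic medium.

Step 6
Reactants: 8 (5S)-5-[(tert-butyldimethylsilyl)oxy]-6,6-dimethylnon-8-en-2-one; 9 tert-butyl 3-oxobutanoate
Product: 10 tert-butyl (6S)-2-acetyl-6-[(tert-butyldimethylsilyl)oxy]-3,7,7-trimethyldeca-2,9-dienoate (E/Z mixture at C2=C3)
Conditions: TiCl4, pyridine, THF, 0 → 25 °C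
Reagents that add atoms: none
Why: Titanium-mediated Knoevenagel condensation at the unhindered methyl ketone installs the alkylidene acetoacetate acceptor (C8, C9, C11, C12); its double-bond geometry is immaterial because C9 and C10 become sp3 in step 8.

Step 7
Reactants: 10 tert-butyl (6S)-2-acetyl-6-[(tert-butyldimethylsilyl)oxy]-3,7,7-trimethyldeca-2,9-dienoate
Product: 11 tert-butyl (6S)-2-acetyl-6-[(tert-butyldimethylsilyl)oxy]-3,7,7-trimethyl-9-oxodec-2-enoate (E/Z mixture)
Conditions: PdCl2 (10 mol%), CuCl, O2 (1 atm), DMF/H2O (7:1), 25 °C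
Reagents that add atoms: water, O
Why: Tsuji–Wacker oxidation should convert the terminal allyl group into the C6 methyl ketone (Markovnikov), the tetrasubstituted electron-poor alkene being inert.

Step 8
Reactants: 11 tert-butyl (6S)-2-acetyl-6-[(tert-butyldimethylsilyl)oxy]-3,7,7-trimethyl-9-oxodec-2-enoate
Product: 14 tert-butyl (1S,4aR,6S,8aS)-6-[(tert-butyldimethylsilyl)oxy]-2,5,5,8a-tetramethyl-4-oxo-1,4,4a,5,6,7,8,8a-octahydronaphthalene-1-carboxylate, via Michael adduct 12 (not isolated), via aldol 13 (not isolated)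
Conditions: KOt-Bu (1.2 equiv), t-BuOH/THF (1:1), 0.02 M, 25 → 60 °C; then AcOH
Reagents that add atoms: none
Why: KOt-Bu reversibly forms the C5 enolate of the methyl ketone, which adds to C10 of the alkylidene acetoacetate (intramolecular Michael addition, 6-(enolexo)-exo-trig, ring A, bond C5–C10) to give the stabilised β-keto ester anion of 12; proton transfer then lets the C7 enolate attack the C8 acetyl carbonyl (intramolecular aldol, 6-(enolendo)-exo-trig, ring B, bond C7–C8) to 13, which loses water to the conjugated enone. The closest known reaction type is the base-mediated Michael addition/aldol condensation of 2-acetyl-5-oxohexanoate esters to 2-methyl-4-oxocyclohex-2-ene-1-carboxylates (a Robinson-type annulation), here run with the Michael step inside a tether so that both rings arise in one operation. C10 is set in the chair-like Michael closure that keeps the C3 silyloxy group, the C5 acetyl arm and the C10 acetoacetate arm equatorial and the C10 methyl axial; because the addition is reversible this is also the thermodynamic outcome, and it relays the C3 configuration to C10, although the equatorial preference of the silyloxy group is only moderate. C5 stays enolisable (α to the C6 ketone) and should settle as the trans ring fusion; C9 is enolisable, is drawn as the equatorial ester, and is erased in step 9. The step needs C5 and not C7 to add to C10 (six- against eight-membered ring), the C7-to-C8 aldol and not the C12-to-C6 aldol (the acetoacetate ketone is the more electrophilic carbonyl and the C6 ketone lies between hindered centres), and no Claisen attack on the ester (tert-butyl ester, bulky base).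

Step 9
Reactants: 14 tert-butyl (1S,4aR,6S,8aS)-6-[(tert-butyldimethylsilyl)oxy]-2,5,5,8a-tetramethyl-4-oxo-1,4,4a,5,6,7,8,8a-octahydronaphthalene-1-carboxylate
Product: 16 tert-butyl (4aR,6S,8aS)-6-[(tert-butyldimethylsilyl)oxy]-2,5,5,8a-tetramethyl-4-{[(trifluoromethyl)sulfonyl]oxy}-4a,5,6,7,8,8a-hexahydronaphthalene-1-carboxylate, via potassium dienolate 15 (not isolated)
Conditions: KN(SiMe3)2, THF, −78 °C; then PhNTf2, −78 → 0 °C
Reagents that add atoms: N-phenylbis(trifluoromethanesulfonimide), O=S(=O)(N(c1ccccc1)S(=O)(=O)C(F)(F)F)C(F)(F)F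
Why: Deprotonation at C9 of the vinylogous β-keto ester gives the extended enolate, which should be O-sulfonylated at the C6 oxygen (enol triflate formation), fixing C6=C7 and deliberately erasing C9 (a double-bond isomer of 14 conjugated with the ester would give the same enolate).

Step 10
Reactants: 16 tert-butyl (4aR,6S,8aS)-6-[(tert-butyldimethylsilyl)oxy]-2,5,5,8a-tetramethyl-4-{[(trifluoromethyl)sulfonyl]oxy}-4a,5,6,7,8,8a-hexahydronaphthalene-1-carboxylate
Product: 17 tert-butyl (4aR,6S,8aS)-6-[(tert-butyldimethylsilyl)oxy]-2,5,5,8a-tetramethyl-4a,5,6,7,8,8a-hexahydronaphthalene-1-carboxylate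
Conditions: Pd(OAc)2 (5 mol%), PPh3 (10 mol%), HCO2H, n-Bu3N, DMF, 60 °C
Reagents that add atoms: none
Why: Palladium-catalysed formate reduction of the enol triflate (oxidative addition of zerovalent palladium, formate exchange, decarboxylation, reductive elimination) should replace the C6 oxygen by hydrogen and leave the C6=C7 bond in place.

Step 11
Reactants: 17 tert-butyl (4aR,6S,8aS)-6-[(tert-butyldimethylsilyl)oxy]-2,5,5,8a-tetramethyl-4a,5,6,7,8,8a-hexahydronaphthalene-1-carboxylate
Product: 19 tert-butyl (1S,4aR,6S,8aS)-6-[(tert-butyldimethylsilyl)oxy]-5,5,8a-trimethyl-2-methylidene-1,2,4a,5,6,7,8,8a-octahydronaphthalene-1-carboxylate, via lithium trienolate 18 (not isolated)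
Conditions: LiN(i-Pr)2, THF/DMPU, −78 °C; then AcOH in THF, −78 °C
Reagents that add atoms: none
Why: Deconjugative protonation in which LiN(i-Pr)2 removes a hydrogen from the C8 methyl group lying cis to the ester, and kinetic protonation of the trienolate at the α-carbon C9 from the face anti to the axial C10 methyl should give the exocyclic C8=C12 bond and the 9α-H configuration.

Step 12
Reactants: 19 tert-butyl (1S,4aR,6S,8aS)-6-[(tert-butyldimethylsilyl)oxy]-5,5,8a-trimethyl-2-methylidene-1,2,4a,5,6,7,8,8a-octahydronaphthalene-1-carboxylate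
Product: 20 [(1S,4aR,6S,8aS)-6-[(tert-butyldimethylsilyl)oxy]-5,5,8a-trimethyl-2-methylidene-1,2,4a,5,6,7,8,8a-octahydronaphthalen-1-yl]methanol
Conditions: i-Bu2AlH (3 equiv), CH2Cl2, −78 → 0 °C; aq. potassium sodium tartrate
Reagents that add atoms: none
Why: Hydride reduction of the ester with i-Bu2AlH should give the primary alcohol C11 under non-basic conditions, so the allylic C9 centre is neither epimerised nor reconjugated.

Step 13
Reactants: 20 [(1S,4aR,6S,8aS)-6-[(tert-butyldimethylsilyl)oxy]-5,5,8a-trimethyl-2-methylidene-1,2,4a,5,6,7,8,8a-octahydronaphthalen-1-yl]methanol; 21 7-hydroxy-2H-chromen-2-one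
Product: 22 7-{[(1S,4aR,6S,8aS)-6-[(tert-butyldimethylsilyl)oxy]-5,5,8a-trimethyl-2-methylidene-1,2,4a,5,6,7,8,8a-octahydronaphthalen-1-yl]methoxy}-2H-chromen-2-one
Conditions: PPh3, diisopropyl azodicarboxylate, THF, 0 → 25 °C
Reagents that add atoms: none
Why: Mitsunobu etherification of the primary alcohol by the acidic 7-hydroxycoumarin should form the C11–O aryl ether at a carbon that is not a stereocentre.

Step 14
Reactants: 22 7-{[(1S,4aR,6S,8aS)-6-[(tert-butyldimethylsilyl)oxy]-5,5,8a-trimethyl-2-methylidene-1,2,4a,5,6,7,8,8a-octahydronaphthalen-1-yl]methoxy}-2H-chromen-2-one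
Product: 23 7-{[(1S,4aR,6S,8aS)-6-hydroxy-5,5,8a-trimethyl-2-methylidene-1,2,4a,5,6,7,8,8a-octahydronaphthalen-1-yl]methoxy}-2H-chromen-2-one
Conditions: HF·pyridine, pyridine/THF, 0 → 25 °C
Reagents that add atoms: none
Why: Buffered fluoride desilylation should free the 3β-hydroxyl without touching the diene or the coumarin lactone.

**Compound list**
1 | 2,2-dimethylpent-4-enal | C=CCC(C)(C)C=O | starting material
2 | 2-(2-bromoethyl)-2-methyl-1,3-dioxolane | CC1(CCBr)OCCO1 | starting material
3 | [2-(2-methyl-1,3-dioxolan-2-yl)ethyl]magnesium bromide | CC1(CC[Mg]Br)OCCO1 | intermediate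
4 | rac-4,4-dimethyl-1-(2-methyl-1,3-dioxolan-2-yl)hept-6-en-3-ol | C=CCC(C)(C)C(O)CCC1(C)OCCO1 | intermediate
5 | 4,4-dimethyl-1-(2-methyl-1,3-dioxolan-2-yl)hept-6-en-3-one | C=CCC(C)(C)C(=O)CCC1(C)OCCO1 | intermediate
6 | (3S)-4,4-dimethyl-1-(2-methyl-1,3-dioxolan-2-yl)hept-6-en-3-ol | C=CCC(C)(C)[C@@H](O)CCC1(C)OCCO1 | intermediate
7 | tert-butyl{[(3S)-4,4-dimethyl-1-(2-methyl-1,3-dioxolan-2-yl)hept-6-en-3-yl]oxy}dimethylsilane | C=CCC(C)(C)[C@@H](O[Si](C)(C)C(C)(C)C)CCC1(C)OCCO1 | intermediate
8 | (5S)-5-[(tert-butyldimethylsilyl)oxy]-6,6-dimethylnon-8-en-2-one | C=CCC(C)(C)[C@@H](O[Si](C)(C)C(C)(C)C)CCC(C)=O | intermediate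
9 | tert-butyl 3-oxobutanoate (tert-butyl acetoacetate) | CC(=O)CC(=O)OC(C)(C)C | starting material
10 | tert-butyl (6S)-2-acetyl-6-[(tert-butyldimethylsilyl)oxy]-3,7,7-trimethyldeca-2,9-dienoate, E/Z mixture | C=CCC(C)(C)[C@@H](O[Si](C)(C)C(C)(C)C)CCC(C)=C(C(C)=O)C(=O)OC(C)(C)C | intermediate
11 | tert-butyl (6S)-2-acetyl-6-[(tert-butyldimethylsilyl)oxy]-3,7,7-trimethyl-9-oxodec-2-enoate, E/Z mixture | CC(=O)CC(C)(C)[C@@H](O[Si](C)(C)C(C)(C)C)CCC(C)=C(C(C)=O)C(=O)OC(C)(C)C | intermediate
12 | tert-butyl 2-[(1S,2R,4S)-2-acetyl-4-[(tert-butyldimethylsilyl)oxy]-1,3,3-trimethylcyclohexyl]-3-oxobutanoate, epimers at C2 of the butanoate | CC(=O)[C@H]1C(C)(C)[C@@H](O[Si](C)(C)C(C)(C)C)CC[C@]1(C)C(C(C)=O)C(=O)OC(C)(C)C | intermediate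
13 | tert-butyl (4aR,6S,8aS)-6-[(tert-butyldimethylsilyl)oxy]-2-hydroxy-2,5,5,8a-tetramethyl-4-oxodecahydronaphthalene-1-carboxylate, C1 and C2 undefined | CC1(O)CC(=O)[C@H]2C(C)(C)[C@@H](O[Si](C)(C)C(C)(C)C)CC[C@]2(C)C1C(=O)OC(C)(C)C | intermediate
14 | tert-butyl (1S,4aR,6S,8aS)-6-[(tert-butyldimethylsilyl)oxy]-2,5,5,8a-tetramethyl-4-oxo-1,4,4a,5,6,7,8,8a-octahydronaphthalene-1-carboxylate | CC1=CC(=O)[C@H]2C(C)(C)[C@@H](O[Si](C)(C)C(C)(C)C)CC[C@]2(C)[C@H]1C(=O)OC(C)(C)C | intermediate
15 | potassium extended enolate of 14 (C6 oxido, C6=C7 and C8=C9; 4aR,6S,8aS) | CC=1C=C([O-])[C@H]2C(C)(C)[C@@H](O[Si](C)(C)C(C)(C)C)CC[C@]2(C)C=1C(=O)OC(C)(C)C.[K+] | intermediate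
16 | tert-butyl (4aR,6S,8aS)-6-[(tert-butyldimethylsilyl)oxy]-2,5,5,8a-tetramethyl-4-{[(trifluoromethyl)sulfonyl]oxy}-4a,5,6,7,8,8a-hexahydronaphthalene-1-carboxylate | CC=1C=C(OS(=O)(=O)C(F)(F)F)[C@H]2C(C)(C)[C@@H](O[Si](C)(C)C(C)(C)C)CC[C@]2(C)C=1C(=O)OC(C)(C)C | intermediate
17 | tert-butyl (4aR,6S,8aS)-6-[(tert-butyldimethylsilyl)oxy]-2,5,5,8a-tetramethyl-4a,5,6,7,8,8a-hexahydronaphthalene-1-carboxylate | CC=1C=C[C@H]2C(C)(C)[C@@H](O[Si](C)(C)C(C)(C)C)CC[C@]2(C)C=1C(=O)OC(C)(C)C | intermediate
18 | lithium trienolate of 17 (deprotonated at the C8 methyl; ester enolate at C9; 4aR,6S,8aS) | C=C1C=C[C@H]2C(C)(C)[C@@H](O[Si](C)(C)C(C)(C)C)CC[C@]2(C)C1=C([O-])OC(C)(C)C.[Li+] | intermediate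
19 | tert-butyl (1S,4aR,6S,8aS)-6-[(tert-butyldimethylsilyl)oxy]-5,5,8a-trimethyl-2-methylidene-1,2,4a,5,6,7,8,8a-octahydronaphthalene-1-carboxylate | C=C1C=C[C@H]2C(C)(C)[C@@H](O[Si](C)(C)C(C)(C)C)CC[C@]2(C)[C@H]1C(=O)OC(C)(C)C | intermediate
20 | [(1S,4aR,6S,8aS)-6-[(tert-butyldimethylsilyl)oxy]-5,5,8a-trimethyl-2-methylidene-1,2,4a,5,6,7,8,8a-octahydronaphthalen-1-yl]methanol | C=C1C=C[C@H]2C(C)(C)[C@@H](O[Si](C)(C)C(C)(C)C)CC[C@]2(C)[C@H]1CO | intermediate
21 | 7-hydroxy-2H-chromen-2-one (umbelliferone) | Oc1ccc2ccc(=O)oc2c1 | starting material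
22 | 7-{[(1S,4aR,6S,8aS)-6-[(tert-butyldimethylsilyl)oxy]-5,5,8a-trimethyl-2-methylidene-1,2,4a,5,6,7,8,8a-octahydronaphthalen-1-yl]methoxy}-2H-chromen-2-one | C=C1C=C[C@H]2C(C)(C)[C@@H](O[Si](C)(C)C(C)(C)C)CC[C@]2(C)[C@H]1COc1ccc2ccc(=O)oc2c1 | intermediate
23 | 7-{[(1S,4aR,6S,8aS)-6-hydroxy-5,5,8a-trimethyl-2-methylidene-1,2,4a,5,6,7,8,8a-octahydronaphthalen-1-yl]methoxy}-2H-chromen-2-one | C=C1C=C[C@H]2C(C)(C)[C@@H](O)CC[C@]2(C)[C@H]1COc1ccc2ccc(=O)oc2c1 | target

Total step count: 14. Longest linear sequence: 14 steps (1 → 23); 9 and 21 enter at steps 6 and 13.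

**Steps most likely to fail**

Step 8. The ring A closure joins an enolate carbon next to the quaternary C4 to a fully substituted acceptor carbon. Reversible γ-deprotonation of the alkylidene acetoacetate or retro-Michael cleavage may outrun C–C bond formation, and the relay of configuration from C3 to C10 may be incomplete. The fallback separates the two bond formations and changes the donor from an enolate to an enamine. Starting from 11, condensation with pyrrolidine (benzene, 4 Å sieves) should give the pyrrolidine enamine F1, whose neutral C5 carbon should add to the acceptor on warming (Stork enamine Michael addition) to give the cyclised enamine F2. Hydrolysis with aqueous acetic acid should deliver the Michael adduct 12 as an isolated compound. A separate acid-catalysed aldol condensation (p-toluenesulfonic acid, benzene, water removal) should then close ring B and rejoin the route at 14.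

Step 11. Deprotonation may occur at C5–H instead of the C8 methyl, reprotonation may return the conjugated ester, or facial selectivity at C9 may be poor. The fallback keeps the thermodynamically set C9 centre of 14 and removes the C6 oxygen by a 1,4-dehydration. Starting from 14, Luche reduction (NaBH4, CeCl3·7H2O, MeOH, −20 °C) from the less hindered α face should give the 6β allylic alcohol F3. 2,4-Dinitrobenzenesulfenyl chloride and Et3N should convert it into the sulfenate ester F4. On warming in 1,2-dichloroethane this should rearrange suprafacially (Mislow–Evans-type [2,3] shift) to the C8 allylic sulfoxide F5, which undergoes thermal syn elimination. Because sulfur arrives on the β face at C8 and H9 is α, only the C8 methyl hydrogens are syn, so the exocyclic methylene and the C6=C7 bond should form together, rejoining the route at 19.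

Step 13. Displacement at the β-branched, neopentyl-like C11 oxyphosphonium centre may be slow, giving recovered alcohol or elimination. The fallback forms the aryl–oxygen bond instead of the alkyl–oxygen bond and makes no new compound (F0). Starting from 20, Buchwald–Hartwig etherification with commercial 7-bromo-2H-chromen-2-one (Pd(OAc)2, t-BuBrettPhos, Cs2CO3, toluene, 80 °C) should give 22 directly.

**Further compounds**
F1 | step 8 | pyrrolidine enamine of 11 (C5=C6 enamine; 3S) | CC(=CC(C)(C)[C@@H](O[Si](C)(C)C(C)(C)C)CCC(C)=C(C(C)=O)C(=O)OC(C)(C)C)N1CCCC1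
F2 | step 8 | pyrrolidine enamine of Michael adduct 12 (C6=C7 enamine; ring configured as 12) | C=C(N1CCCC1)[C@H]1C(C)(C)[C@@H](O[Si](C)(C)C(C)(C)C)CC[C@]1(C)C(C(C)=O)C(=O)OC(C)(C)C
F3 | step 11 | tert-butyl (1S,4R,4aR,6S,8aS)-6-[(tert-butyldimethylsilyl)oxy]-4-hydroxy-2,5,5,8a-tetramethyl-1,4,4a,5,6,7,8,8a-octahydronaphthalene-1-carboxylate | CC1=C[C@@H](O)[C@H]2C(C)(C)[C@@H](O[Si](C)(C)C(C)(C)C)CC[C@]2(C)[C@H]1C(=O)OC(C)(C)C
F4 | step 11 | 2,4-dinitrobenzenesulfenate ester of F3 (at the C6 oxygen, configured as F3) | CC1=C[C@@H](OSc3ccc(cc3[N+](=O)[O-])[N+](=O)[O-])[C@H]2C(C)(C)[C@@H](O[Si](C)(C)C(C)(C)C)CC[C@]2(C)[C@H]1C(=O)OC(C)(C)C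
F5 | step 11 | C8 (2,4-dinitrophenyl)sulfinyl compound with C6=C7, sulfur on the face of the C10 methyl, otherwise configured as 14 | C[C@]1(S(=O)c3ccc(cc3[N+](=O)[O-])[N+](=O)[O-])C=C[C@H]2C(C)(C)[C@@H](O[Si](C)(C)C(C)(C)C)CC[C@]2(C)[C@H]1C(=O)OC(C)(C)C
F0 | step 13 | none | none
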